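**Retrosynthetic overview**
1. Target 28 ← acetylation of 27; the 1,2-dioxane ← transannular SN2 of a C8 hydroperoxide anion on a C11 allylic phosphate (inversion at C11), the hydroperoxide coming from perhydrolysis of a (7R,8S)-epoxide at C8 (inversion at C8).
2. The 14-membered ring and the cis-fused α-methylene-γ-lactone ← one proposed catalyst-controlled chromium-catalysed macrocyclising 2-(methoxycarbonyl)allylation (C1–C2 bond) of bromo enal 21.
3. 21 ← Z-enone 13 (CBS reduction sets C11; the C1 arm is built by oxidation, Baylis–Hillman-type vinylalumination and SN2' bromination).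
4. 13 ← west Weinreb amide 9 (C2–C11) + east Z-alkenyl iodide 11 (C12–C14, C1).
5. 9 ← Sharpless epoxidation of Z-allylic alcohol 6 (Johnson–Claisen for 3E, Still–Gennari for the Z-alkene). Ring order: epoxide, then macrocycle and lactone together, then 1,2-dioxane.

Assumption and convention: positions use cembrane numbering (ring C1–C14, lactone C15–C17 on C1/C2, methyls C18–C20 on C4, C8, C12); 1, 10 and all reagents are taken as catalogue chemicals; the sense of induction of the chromium ligand in step 18 is assumed from the intermolecular reaction, and the antipodal ligand is used if it proves opposite.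

Step 1
Reactants: 1 (tert-butyldiphenylsilyloxy)acetaldehyde
Product: 2 rac-1-(tert-butyldiphenylsilyloxy)-3-methylbut-3-en-2-ol
Conditions: isopropenylmagnesium bromide, THF, −78 → 0 °C
Reagents that add atoms: isopropenylmagnesium bromide CC(=C)[Mg]Br
Why: Grignard addition to the aldehyde gives the isopropenyl carbinol for the Claisen step; its stereocentre is racemic and is destroyed in step 2.

Step 2
Reactants: 2 rac-1-(tert-butyldiphenylsilyloxy)-3-methylbut-3-en-2-ol
Product: 3 ethyl (4E)-6-(tert-butyldiphenylsilyloxy)-4-methylhex-4-enoate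
Conditions: CH3C(OEt)3, propionic acid (cat.), 140 °C
Reagents that add atoms: triethyl orthoacetate CC(OCC)(OCC)OCC
Why: Johnson–Claisen rearrangement through a chair transition state with the CH2OSi group equatorial gives the 3E trisubstituted alkene (C3=C4) and adds C6–C7.

Step 3
Reactants: 3 ethyl (4E)-6-(tert-butyldiphenylsilyloxy)-4-methylhex-4-enoate
Product: 4 (4E)-6-(tert-butyldiphenylsilyloxy)-4-methylhex-4-enal
Conditions: iBu2AlH (1.05 equiv), CH2Cl2, −78 °C
Reagents that add atoms: none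
Why: Partial ester reduction stops at the aldehyde because the aluminium hemiacetal is stable at −78 °C.

Step 4
Reactants: 4 (4E)-6-(tert-butyldiphenylsilyloxy)-4-methylhex-4-enal
Product: 5 methyl (2Z,6E)-8-(tert-butyldiphenylsilyloxy)-2,6-dimethylocta-2,6-dienoate
Conditions: (CF3CH2O)2P(O)CH(CH3)CO2CH3, KN(SiMe3)2, 18-crown-6, THF, −78 °C
Reagents that add atoms: methyl 2-[bis(2,2,2-trifluoroethoxy)phosphoryl]propanoate COC(=O)C(C)P(=O)(OCC(F)(F)F)OCC(F)(F)F
Why: Still–Gennari olefination gives the Z-trisubstituted enoate under kinetic control, which places C6 and C9 cis on the future C7=C8 unit.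

Step 5
Reactants: 5 methyl (2Z,6E)-8-(tert-butyldiphenylsilyloxy)-2,6-dimethylocta-2,6-dienoate
Product: 6 (2Z,6E)-8-(tert-butyldiphenylsilyloxy)-2,6-dimethylocta-2,6-dien-1-ol
Conditions: iBu2AlH (2.2 equiv), CH2Cl2, −78 → 0 °C
Reagents that add atoms: none
Why: 1,2-Reduction of the enoate gives the Z-allylic alcohol without touching the alkene geometry.

Step 6
Reactants: 6 (2Z,6E)-8-(tert-butyldiphenylsilyloxy)-2,6-dimethylocta-2,6-dien-1-ol
Product: 7 [(2S,3R)-3-[(3E)-5-(tert-butyldiphenylsilyloxy)-3-methylpent-3-enyl]-2-methyloxiran-2-yl]methanol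
Conditions: Ti(OiPr)4 (10 mol %), L-(+)-diethyl tartrate (12 mol %), t-BuOOH, 4 Å molecular sieves, CH2Cl2, −20 °C
Reagents that add atoms: tert-butyl hydroperoxide CC(C)(C)OO
Why: Sharpless asymmetric epoxidation epoxidises only the allylic-alcohol alkene, and the L-(+)-tartrate face rule on this Z-alkene gives the cis epoxide with C7 R and C8 S.

Step 7
Reactants: 7 [(2S,3R)-3-[(3E)-5-(tert-butyldiphenylsilyloxy)-3-methylpent-3-enyl]-2-methyloxiran-2-yl]methanol
Product: 9 3-[(2S,3R)-3-[(3E)-5-(tert-butyldiphenylsilyloxy)-3-methylpent-3-enyl]-2-methyloxiran-2-yl]-N-methoxy-N-methylpropanamide (west fragment), via epoxy triflate 8 (not isolated)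
Conditions: Tf2O, 2,6-lutidine, CH2Cl2, −78 °C; then LiCH2C(O)N(OCH3)CH3 [from CH3C(O)N(OCH3)CH3 + LiN(iPr)2], THF, −78 → −40 °C
Reagents that add atoms: trifluoromethanesulfonic anhydride O=S(=O)(OS(=O)(=O)C(F)(F)F)C(F)(F)F (for 8); N-methoxy-N-methylacetamide CC(=O)N(C)OC
Why: SN2 C-alkylation of an amide enolate by the primary epoxy triflate forms C9–C10 and leaves the hindered trisubstituted epoxide intact.

Step 8
Reactants: 10 3-(tert-butyldimethylsilyloxy)propanal
Product: 11 tert-butyl[(3Z)-4-iodopent-3-enyloxy]dimethylsilane (east fragment)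
Conditions: [Ph3PCH2CH3]I, n-BuLi, THF, 0 °C; I2, −78 °C; NaN(SiMe3)2, −20 °C; then 10, −78 → −20 °C
Reagents that add atoms: ethyltriphenylphosphonium iodide CC[P+](c1ccccc1)(c1ccccc1)c1ccccc1.[I-]; iodine [I][I]
Why: Wittig olefination with the α-iodo ylide (Stork–Zhao type) gives the Z-2-iodoalkene, so iodine, later replaced by C11, is cis to C14.

Step 9
Reactants: 11 tert-butyl[(3Z)-4-iodopent-3-enyloxy]dimethylsilane; 9 west Weinreb amide
Product: 13 linear Z-enone (C2 OTBDPS; 3E; 7R,8S-epoxide; C11 ketone; 12Z; C1 OTBS), via alkenyllithium 12 (not isolated)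
Conditions: t-BuLi (2.1 equiv), Et2O, −78 °C; then 9, −78 → −30 °C
Reagents that add atoms: tert-butyllithium [Li]C(C)(C)C (for 12)
Why: Iodine–lithium exchange retains the alkene geometry and Weinreb ketone synthesis stops at the ketone through the chelated tetrahedral intermediate, forming C11–C12.

Step 10
Reactants: 13 linear Z-enone
Product: 14 (11R)-allylic alcohol (C2 OTBDPS; 3E; 7R,8S-epoxide; 11R-OH; 12Z; C1 OTBS)
Conditions: (S)-2-methyl-CBS-oxazaborolidine [(S)-1-methyl-3,3-diphenyltetrahydro-1H,3H-pyrrolo[1,2-c][1,3,2]oxazaborole] (0.5 equiv), catecholborane, toluene, −78 °C; aq. NaOH work-up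
Reagents that add atoms: none
Why: Corey–Bakshi–Shibata reduction with the α-methylalkenyl group as the large substituent delivers hydride under reagent control to give the 11R alcohol.

Step 11
Reactants: 14 (11R)-allylic alcohol
Product: 15 (11R)-4-methoxybenzyl ether of 14
Conditions: KN(SiMe3)2, 4-methoxybenzyl bromide, THF, −78 → 0 °C
Reagents that add atoms: 4-methoxybenzyl bromide COc1ccc(CBr)cc1
Why: Williamson etherification at low temperature protects C11–OH before the alkoxide or any acid can open the 7,8-epoxide to a tetrahydrofuran.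

Step 12
Reactants: 15 (11R)-4-methoxybenzyl ether
Product: 16 primary C1 alcohol (15 without the TBS group)
Conditions: HF·pyridine, pyridine, THF, 0 °C
Reagents that add atoms: none
Why: Buffered fluoride desilylation removes the primary TBS ether much faster than the TBDPS ether and tolerates the epoxide.

Step 13
Reactants: 16 primary C1 alcohol
Product: 17 C1 aldehyde (β,γ-unsaturated; 12Z kept)
Conditions: Dess–Martin periodinane, NaHCO3, CH2Cl2, 0 °C
Reagents that add atoms: none
Why: Buffered Dess–Martin oxidation gives the β,γ-unsaturated aldehyde without moving the alkene into conjugation.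

Step 14
Reactants: 17 C1 aldehyde
Product: 18 Baylis–Hillman-type alcohol (methyl 2-methylidene-3-hydroxy ester at C1; C1 epimers; C15 α-carbon; C16 ester; C17 CH2)
Conditions: methyl propiolate, iBu2AlH, N-methylmorpholine N-oxide, THF, 0 °C; then 17, 0 °C → rt
Reagents that add atoms: methyl propiolate C#CC(=O)OC
Why: Vinylalumination (hydroalumination of the propiolate, then 1,2-addition of the α-aluminoacrylate) gives the Baylis–Hillman adduct without the amine base that would isomerise the aldehyde.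

Step 15
Reactants: 18 Baylis–Hillman-type alcohol
Product: 19 diol (C2 OH; C1 OH; 18 without the TBDPS group)
Conditions: HF·pyridine, pyridine, THF, rt
Reagents that add atoms: none
Why: Fluoride desilylation of the allylic TBDPS ether is done before the allylic bromide exists, so no bromide is exposed to pyridine or fluoride.

Step 16
Reactants: 19 diol
Product: 20 enal (C2 aldehyde; 3E) still carrying the C1 carbinol
Conditions: MnO2, CH2Cl2, rt
Reagents that add atoms: none
Why: MnO2 oxidises the electron-rich primary allylic alcohol far faster than the secondary carbinol next to the electron-poor acrylate.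

Step 17
Reactants: 20 enal
Product: 21 bromo enal: methyl (2Z)-2-(bromomethyl)alk-2-enoate (C1=C15; C17–Br; C14 cis to CH2Br) with C2 enal; 7R,8S-epoxide; 11R-OPMB
Conditions: N-bromosuccinimide, (CH3)2S, CH2Cl2, −20 → 0 °C
Reagents that add atoms: N-bromosuccinimide O=C1CCC(=O)N1Br
Why: Corey–Kim-type activation followed by SN2' attack of bromide converts the Baylis–Hillman alcohol into the thermodynamically preferred Z-2-(bromomethyl)enoate under near-neutral conditions.

Step 18
Reactants: 21 bromo enal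
Product: 23 (1S,2S,7R,8S,11R)-11-(4-methoxybenzyloxy)-7,8-epoxycembra-3E,12Z,15(17)-trien-16,2-olide, via macrocyclic hydroxy ester 22 (not isolated)
Conditions: CrCl2 (15 mol %), (R,R)-1,8-bis(4-isopropyl-4,5-dihydro-1,3-oxazol-2-yl)-3,6-diphenyl-9H-carbazole (17 mol %), iPr2NEt (30 mol %), Mn powder, Cp2ZrCl2, THF/CH3CN, rt, syringe-pump addition to 1 mM
Reagents that add atoms: none
Why: Proposed new method: a catalyst-controlled macrocyclising chromium-catalysed 2-(alkoxycarbonyl)allylation, in which the CrCl2/bis(oxazolinyl)carbazole complex reduces the allylic bromide to a γ-substituted allylchromium species (trivalent chromium) that adds through a closed chair transition state to the Re face of the tethered enal to give the syn adduct (C1 S, C2 S), while Mn regenerates divalent chromium and Cp2ZrCl2 releases the alkoxide, which lactonises to the cis-fused α-methylene-γ-butyrolactone inside the new 14-membered ring; the closest known reactions are the intermolecular chromium-catalysed asymmetric carbonyl 2-(alkoxycarbonyl)allylation and stoichiometric CrCl2 (Nozaki–Hiyama) macrocyclisations of allylic bromides onto aldehydes.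

Step 19
Reactants: 23 macrolactone 4-methoxybenzyl ether
Product: 24 (1S,2S,7R,8S,11R)-11-hydroxy-7,8-epoxycembra-3E,12Z,15(17)-trien-16,2-olide
Conditions: DDQ (2,3-dichloro-5,6-dicyano-1,4-benzoquinone), CH2Cl2/pH 7 phosphate buffer, 0 °C
Reagents that add atoms: none
Why: Oxidative cleavage of the 4-methoxybenzyl ether under neutral buffered conditions frees C11–OH without acid that would open the epoxide; 24 is used at once.

Step 20
Reactants: 24 macrolactone alcohol
Product: 25 11-O-diethylphosphoryl derivative of 24 (11R allylic phosphate)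
Conditions: (EtO)2P(O)Cl, Et3N, 4-(dimethylamino)pyridine (cat.), CH2Cl2, 0 °C
Reagents that add atoms: diethyl chlorophosphate CCOP(=O)(Cl)OCC
Why: O-Phosphorylation keeps the C11–O bond (retention) and turns the alcohol into an isolable leaving group under basic conditions.

Step 21
Reactants: 25 allylic phosphate
Product: 26 (1S,2S,7R,8R,11R)-8-hydroperoxy-7-hydroxy-11-(diethoxyphosphoryloxy)cembra-3E,12Z,15(17)-trien-16,2-olide
Conditions: anhydrous H2O2 in Et2O, MoO2(acac)2 (10 mol %), MgSO4, 0 °C → rt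
Reagents that add atoms: hydrogen peroxide OO
Why: Molybdenum-catalysed perhydrolysis opens the trisubstituted epoxide at the tertiary carbon C8 anti to the ring oxygen, so C8 becomes R, C7 keeps its R configuration, and the deactivated alkenes are not epoxidised.

Step 22
Reactants: 26 hydroxy hydroperoxide
Product: 27 (1S,2S,7R,8R,11S)-8,11-epidioxy-7-hydroxycembra-3E,12Z,15(17)-trien-16,2-olide
Conditions: Cs2CO3, DMF, 0 °C, 2 mM
Reagents that add atoms: none
Why: Intramolecular SN2 alkylation (6-exo-tet) of the hydroperoxide anion, the only group acidic enough for carbonate, displaces the allylic phosphate with inversion to give the 1,2-dioxane with C11 S and the Z-alkene untouched.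

Step 23
Reactants: 27 dioxane alcohol
Product: 28 target, (1S,2S,7R,8R,11S)-7-acetoxy-8,11-epidioxycembra-3E,12Z,15(17)-trien-16,2-olide
Conditions: Ac2O, pyridine, 4-(dimethylamino)pyridine (cat.), CH2Cl2, 0 °C → rt
Reagents that add atoms: acetic anhydride CC(=O)OC(C)=O
Why: Nucleophile-catalysed acetylation of the secondary C7 alcohol is mild enough for the dialkyl peroxide and the α-methylene lactone.

**Compound list**
1 | (tert-butyldiphenylsilyloxy)acetaldehyde | CC(C)(C)[Si](c1ccccc1)(c1ccccc1)OCC=O | starting material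
2 | rac-1-(tert-butyldiphenylsilyloxy)-3-methylbut-3-en-2-ol | CC(C)(C)[Si](c1ccccc1)(c1ccccc1)OCC(O)C(C)=C | intermediate
3 | ethyl (4E)-6-(tert-butyldiphenylsilyloxy)-4-methylhex-4-enoate | CC(C)(C)[Si](c1ccccc1)(c1ccccc1)OC/C=C(\C)CCC(=O)OCC | intermediate
4 | (4E)-6-(tert-butyldiphenylsilyloxy)-4-methylhex-4-enal | CC(C)(C)[Si](c1ccccc1)(c1ccccc1)OC/C=C(\C)CCC=O | intermediate
5 | methyl (2Z,6E)-8-(tert-butyldiphenylsilyloxy)-2,6-dimethylocta-2,6-dienoate | CC(C)(C)[Si](c1ccccc1)(c1ccccc1)OC/C=C(\C)CC/C=C(/C)C(=O)OC | intermediate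
6 | (2Z,6E)-8-(tert-butyldiphenylsilyloxy)-2,6-dimethylocta-2,6-dien-1-ol | CC(C)(C)[Si](c1ccccc1)(c1ccccc1)OC/C=C(\C)CC/C=C(/C)CO | intermediate
7 | [(2S,3R)-3-[(3E)-5-(tert-butyldiphenylsilyloxy)-3-methylpent-3-enyl]-2-methyloxiran-2-yl]methanol | CC(C)(C)[Si](c1ccccc1)(c1ccccc1)OC/C=C(\C)CC[C@H]1O[C@@]1(C)CO | intermediate
8 | trifluoromethanesulfonate ester of 7 (epoxy triflate) | CC(C)(C)[Si](c1ccccc1)(c1ccccc1)OC/C=C(\C)CC[C@H]1O[C@@]1(C)COS(=O)(=O)C(F)(F)F | intermediate
9 | 3-[(2S,3R)-3-[(3E)-5-(tert-butyldiphenylsilyloxy)-3-methylpent-3-enyl]-2-methyloxiran-2-yl]-N-methoxy-N-methylpropanamide (west fragment) | CC(C)(C)[Si](c1ccccc1)(c1ccccc1)OC/C=C(\C)CC[C@H]1O[C@@]1(C)CCC(=O)N(C)OC | intermediate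
10 | 3-(tert-butyldimethylsilyloxy)propanal | CC(C)(C)[Si](C)(C)OCCC=O | starting material
11 | tert-butyl[(3Z)-4-iodopent-3-enyloxy]dimethylsilane (east fragment) | C/C(I)=C/CCO[Si](C)(C)C(C)(C)C | intermediate
12 | alkenyllithium from 11 (Li in place of I; alkene geometry kept) | C/C([Li])=C/CCO[Si](C)(C)C(C)(C)C | intermediate
13 | linear Z-enone (C2 OTBDPS; 3E; 7R,8S-epoxide; C11 ketone; 12Z; C1 OTBS) | CC(C)(C)[Si](c1ccccc1)(c1ccccc1)OC/C=C(\C)CC[C@H]1O[C@@]1(C)CCC(=O)/C(C)=C\CCO[Si](C)(C)C(C)(C)C | intermediate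
14 | (11R)-allylic alcohol from 13 | CC(C)(C)[Si](c1ccccc1)(c1ccccc1)OC/C=C(\C)CC[C@H]1O[C@@]1(C)CC[C@@H](O)/C(C)=C\CCO[Si](C)(C)C(C)(C)C | intermediate
15 | (11R)-4-methoxybenzyl ether of 14 | CC(C)(C)[Si](c1ccccc1)(c1ccccc1)OC/C=C(\C)CC[C@H]1O[C@@]1(C)CC[C@@H](OCc1ccc(OC)cc1)/C(C)=C\CCO[Si](C)(C)C(C)(C)C | intermediate
16 | primary C1 alcohol (15 without TBS) | CC(C)(C)[Si](c1ccccc1)(c1ccccc1)OC/C=C(\C)CC[C@H]1O[C@@]1(C)CC[C@@H](OCc1ccc(OC)cc1)/C(C)=C\CCO | intermediate
17 | C1 aldehyde (β,γ-unsaturated) | CC(C)(C)[Si](c1ccccc1)(c1ccccc1)OC/C=C(\C)CC[C@H]1O[C@@]1(C)CC[C@@H](OCc1ccc(OC)cc1)/C(C)=C\CC=O | intermediate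
18 | Baylis–Hillman-type alcohol (C1 epimers) | CC(C)(C)[Si](c1ccccc1)(c1ccccc1)OC/C=C(\C)CC[C@H]1O[C@@]1(C)CC[C@@H](OCc1ccc(OC)cc1)/C(C)=C\CC(O)C(=C)C(=O)OC | intermediate
19 | diol (C2 OH; C1 OH) | OC/C=C(\C)CC[C@H]1O[C@@]1(C)CC[C@@H](OCc1ccc(OC)cc1)/C(C)=C\CC(O)C(=C)C(=O)OC | intermediate
20 | enal with C1 carbinol | O=C/C=C(\C)CC[C@H]1O[C@@]1(C)CC[C@@H](OCc1ccc(OC)cc1)/C(C)=C\CC(O)C(=C)C(=O)OC | intermediate
21 | bromo enal, methyl (2Z)-2-(bromomethyl)alk-2-enoate with C2 enal | O=C/C=C(\C)CC[C@H]1O[C@@]1(C)CC[C@@H](OCc1ccc(OC)cc1)/C(C)=C\C/C=C(\CBr)C(=O)OC | intermediate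
22 | macrocyclic hydroxy ester (1S,2S; C2 OH; C1 bears C(=CH2)CO2CH3) | O[C@H]1/C=C(\C)CC[C@H]2O[C@@]2(C)CC[C@@H](OCc2ccc(OC)cc2)/C(C)=C\C[C@H]1C(=C)C(=O)OC | intermediate
23 | (1S,2S,7R,8S,11R)-11-(4-methoxybenzyloxy)-7,8-epoxycembra-3E,12Z,15(17)-trien-16,2-olide | C=C1C(=O)O[C@H]2/C=C(\C)CC[C@H]3O[C@@]3(C)CC[C@@H](OCc3ccc(OC)cc3)/C(C)=C\C[C@@H]12 | intermediate
24 | (1S,2S,7R,8S,11R)-11-hydroxy-7,8-epoxycembra-3E,12Z,15(17)-trien-16,2-olide | C=C1C(=O)O[C@H]2/C=C(\C)CC[C@H]3O[C@@]3(C)CC[C@@H](O)/C(C)=C\C[C@@H]12 | intermediate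
25 | 11-O-diethylphosphoryl derivative of 24 | C=C1C(=O)O[C@H]2/C=C(\C)CC[C@H]3O[C@@]3(C)CC[C@@H](OP(=O)(OCC)OCC)/C(C)=C\C[C@@H]12 | intermediate
26 | (1S,2S,7R,8R,11R)-8-hydroperoxy-7-hydroxy-11-(diethoxyphosphoryloxy)cembra-3E,12Z,15(17)-trien-16,2-olide | C=C1C(=O)O[C@H]2/C=C(\C)CC[C@@H](O)[C@@](OO)(C)CC[C@@H](OP(=O)(OCC)OCC)/C(C)=C\C[C@@H]12 | intermediate
27 | (1S,2S,7R,8R,11S)-8,11-epidioxy-7-hydroxycembra-3E,12Z,15(17)-trien-16,2-olide | C=C1C(=O)O[C@H]2/C=C(\C)CC[C@@H](O)[C@@]3(C)CC[C@H](OO3)/C(C)=C\C[C@@H]12 | intermediate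
28 | (1S,2S,7R,8R,11S)-7-acetoxy-8,11-epidioxycembra-3E,12Z,15(17)-trien-16,2-olide | C=C1C(=O)O[C@H]2/C=C(\C)CC[C@@H](OC(C)=O)[C@@]3(C)CC[C@H](OO3)/C(C)=C\C[C@@H]12 | target

**Step count:** 23 steps in total. Longest linear sequence: 22 steps (from 1 through steps 1–7 and 9–23).

**Three steps most likely to fail**

Step 18 (the proposed new macrocyclisation). The fallback uses known chemistry and closes the ring at a different bond; it sets out from 9 and 11 and comes back to the route at 24.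
- East piece: 11 is desilylated (Bu4NF, THF) to (3Z)-4-iodopent-3-en-1-ol F1, oxidised with Dess–Martin periodinane to (3Z)-4-iodopent-3-enal F2, converted as in step 14 into methyl (5Z)-3-hydroxy-6-iodo-2-methylidenehept-5-enoate F3, and as in step 17 into methyl (2Z,5Z)-2-(bromomethyl)-6-iodohepta-2,5-dienoate F4.
- West piece: 9 is desilylated (HF·pyridine) to the C2 allylic alcohol Weinreb amide F5 and oxidised (MnO2) to the enal Weinreb amide F6.
- Union and ring closure: intermolecular chromium-catalysed asymmetric 2-(alkoxycarbonyl)allylation of F6 with F4 (CrCl2, same ligand, Mn, Cp2ZrCl2; the alkenyl iodide is inert without nickel) gives the cis-lactone alkenyl iodide Weinreb amide F7. Cp2Zr(H)Cl reduces the amide to the C11 aldehyde F8. A Nozaki–Hiyama–Kishi macrocyclisation (CrCl2, NiCl2 cat., DMSO/THF, high dilution) closes C11–C12 to the macrocyclic C11-epimeric allylic alcohols F9. Dess–Martin oxidation gives the macrocyclic Z-enone F10, and CBS reduction as in step 10 returns 24.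

Step 21 (perhydrolysis of the epoxide next to an allylic phosphate). The fallback exchanges the roles of C8 and C11; it sets out from 24 and comes back at 27. MsCl/Et3N in CH2Cl2 at −40 °C gives the allylic mesylate F11. Excess anhydrous H2O2 in Et2O is added to the same flask and gives, by SN2 with inversion, the (11S)-hydroperoxide F12. Camphorsulfonic acid (cat.) in CH2Cl2 then drives the 6-exo opening of the epoxide at the tertiary C8 with inversion, which gives 27 directly.

Step 22 (SN2 ring closure on the allylic phosphate). The fallback forms the C11–O bond by carbonyl addition and reduction instead of substitution; it sets out from 24 and comes back at 27. Dess–Martin oxidation gives the macrocyclic Z-enone F10. Perhydrolysis as in step 21 gives the C8-hydroperoxy ketone F13, which closes onto the C11 ketone to the bicyclic peroxyhemiketal F14. Et3SiH/BF3·OEt2 in CH2Cl2 at −78 °C reduces the derived peroxycarbenium ion (a known reduction of peroxyketals) to 27. The C11 configuration is then set by hydride delivery under substrate control and must be checked against the main-route material.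

**Further compounds**
F1 | step 18 | (3Z)-4-iodopent-3-en-1-ol | C/C(I)=C/CCO
F2 | step 18 | (3Z)-4-iodopent-3-enal | C/C(I)=C/CC=O
F3 | step 18 | methyl (5Z)-3-hydroxy-6-iodo-2-methylidenehept-5-enoate | C/C(I)=C/CC(O)C(=C)C(=O)OC
F4 | step 18 | methyl (2Z,5Z)-2-(bromomethyl)-6-iodohepta-2,5-dienoate | C/C(I)=C/C/C=C(\CBr)C(=O)OC
F5 | step 18 | C2 allylic alcohol Weinreb amide (9 without TBDPS) | OC/C=C(\C)CC[C@H]1O[C@@]1(C)CCC(=O)N(C)OC
F6 | step 18 | enal Weinreb amide | O=C/C=C(\C)CC[C@H]1O[C@@]1(C)CCC(=O)N(C)OC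
F7 | step 18 | cis-lactone alkenyl iodide Weinreb amide (1S,2S) | C=C1C(=O)O[C@@H](/C=C(\C)CC[C@H]2O[C@@]2(C)CCC(=O)N(C)OC)[C@H]1C/C=C(/C)I
F8 | step 18 | cis-lactone alkenyl iodide C11 aldehyde | C=C1C(=O)O[C@@H](/C=C(\C)CC[C@H]2O[C@@]2(C)CCC=O)[C@H]1C/C=C(/C)I
F9 | step 18 | macrocyclic allylic alcohols (C11 epimers of 24) | C=C1C(=O)O[C@H]2/C=C(\C)CC[C@H]3O[C@@]3(C)CCC(O)/C(C)=C\C[C@@H]12
F10 | step 18 | macrocyclic Z-enone (C11 ketone) | C=C1C(=O)O[C@H]2/C=C(\C)CC[C@H]3O[C@@]3(C)CCC(=O)/C(C)=C\C[C@@H]12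
F11 | step 21 | (11R)-allylic mesylate of 24 | C=C1C(=O)O[C@H]2/C=C(\C)CC[C@H]3O[C@@]3(C)CC[C@@H](OS(C)(=O)=O)/C(C)=C\C[C@@H]12
F12 | step 21 | (11S)-hydroperoxide | C=C1C(=O)O[C@H]2/C=C(\C)CC[C@H]3O[C@@]3(C)CC[C@H](OO)/C(C)=C\C[C@@H]12
F13 | step 22 | C8-hydroperoxy C7-hydroxy C11 ketone | C=C1C(=O)O[C@H]2/C=C(\C)CC[C@@H](O)[C@@](OO)(C)CCC(=O)/C(C)=C\C[C@@H]12
F14 | step 22 | bicyclic peroxyhemiketal (11-hydroxy-8,11-epidioxide) | C=C1C(=O)O[C@H]2/C=C(\C)CC[C@@H](O)[C@@]3(C)CCC(O)(OO3)/C(C)=C\C[C@@H]12
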